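I began from a one-step world: target and isomer of the product A leave one source in a fixed split, so their ratio is one number for the whole run. The flask asked about is the south-west run followed further.

- south-west: solid substrate 0.80 M; the very flask that is asked about, followed so far
- flask: solid substrate 0.80 M; time 20 h

south-west run (percent of the solid substrate charged)

| time / h | target / % | isomer of the product A / % |
|---|---|---|
| 0.333 | 3.9 | 0.2 |
| 1.00 | 15.3 | 0.4 |
| 1.50 | 21.9 | 0.9 |
| 2.50 | 29.1 | 3.8 |
| 4.00 | 15.0 | 5.0 |
| 5.00 | 10.6 | 6.0 |
| 6.00 | 6.9 | 6.0 |

(scatter of a reading: 0.5 percentage points)

- as a solid, counted per litre of solution: solid substrate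
- at the start none of the solid substrate is in solution

* ratio of target to isomer of the product A at 20 min
* ratio of target to isomer of the product A at 20 h

In the south-west run, the reading at 1.00 h gave a ratio of 38.2. I called this the split number, target made per isomer of the product A made, a selectivity factor. It is rough, since that isomer reading of 0.4% carries a scatter of 0.5 percentage points. For 20 min I committed to about 38.2.

Then I tested it. At that split, the whole charge yields 2.55% of isomer, yet the south-west run held more than that, 6.0% at 6.00 h. One number was not enough: the ratio there read 1.15 and was falling, so for 20 h I expected a ratio below one, without a sharper figure.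

The forecast gave 90 and 0.004, holding of the isomer “so it comes from the target rather than in parallel”. Its early ratio stood higher than mine.

The flask gave 39.2 and 0.388.

    starting material → intermediate (k = 0.0120 /s)
    intermediate ⇌ target (K = 1.20, k = 8.30 × 10⁻⁴ /s)
    intermediate ⇌ isomer of the product A (K = 65.0, k = 1.50 × 10⁻⁵ /s)
    solid substrate ⇌ starting material, rate k4*(cs4 - [starting material]) while solid is left; crystals form when [starting material] > cs4 (solubility = 0.370 M, k = 2.80 × 10⁻⁴ /s)
    target ⇌ isomer of the product B (K = 26.0, k = 2.60 × 10⁻⁴ /s)

In this flask, target's half-life for going back through intermediate is 0.28 h, short against 20 h, while that of isomer of the product A is 35 d, long against it. In this flask, isomer of the product A at 20.0 h stood at 8.19%, 3.21 times the split number's ceiling.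

In a second flask with 2.0 M of solid substrate, the split number gives the same 38.2 early and the same 2.55% ceiling. That flask gave a ratio of 39.2 at 20 min and 7.96% of isomer of the product A at 20 h.

The numbers in the tables are simulated with constants of no real substance; the scatter is artificial.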